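**Plan**

- Retrosynthesis: the free hydroxyl of ring B is uncovered from a pivalate (acyl C–O bond). The diaryl ether is then cut between the ring B oxygen and C6 of ring A, giving 2,4-dibromophenol and the monopivalate of 3,6-dibromocatechol.
- Enabling feature: ring A is a 2,4-dibromophenol whose only hydrogen-bearing ortho carbon (C6) carries the ether oxygen. Ring B is a symmetric 3,6-dibromocatechol, so either oxygen gives the same ether and an acyl shift between them changes nothing.
- Ring B is cut further at its two C–Br bonds and two O–CH3 bonds, back to veratrole.
- Forward: veratrole is twice ortho-lithiated and brominated, demethylated and monoacylated. Both benzene rings are bought; they are joined once, by anodic O–H/C–H cross-coupling, and the ester is then removed.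
- Stereochemistry: the target has no stereocentre; the one sp3 carbon on the way is a transient dienone carbon that is lost on enolisation.

Key step: step 4

Remark: 2,4-dibromo-6-fluorobenzaldehyde, used only in a fallback, is taken to be purchasable.

**Route**

Step 1
Reactants: 1 veratrole (1,2-dimethoxybenzene)
Product: 3 1,4-dibromo-2,3-dimethoxybenzene, via 3,6-dilithio-1,2-dimethoxybenzene 2 (not isolated)
Conditions: n-BuLi (3 equiv), TMEDA (3 equiv), Et2O/hexane, 0 °C → rt; then BrCl2C–CCl2Br (3 equiv), THF, −78 °C → rt
Reagents that add atoms: n-butyllithium, [Li]CCCC (lithium of 2 only); 1,2-dibromo-1,1,2,2-tetrachloroethane, BrC(Cl)(Cl)C(Cl)(Cl)Br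
Why: Each methoxy group directs n-BuLi/TMEDA to the neighbouring ring carbon (twofold directed ortho-metalation), and each aryllithium then takes bromine from the polyhaloethane, which collapses to LiBr and tetrachloroethene.

Step 2
Reactants: 3 1,4-dibromo-2,3-dimethoxybenzene
Product: 5 3,6-dibromobenzene-1,2-diol, via 2,4,7-tribromo-1,3,2-benzodioxaborole 4 (not isolated)
Conditions: BBr3 (2.5 equiv), CH2Cl2, −78 °C → rt; then H2O, 0 °C
Reagents that add atoms: boron tribromide, BrB(Br)Br (boron and bromine of 4 only)
Why: BBr3 demethylation of aryl methyl ethers (Lewis acid complexation, then bromide attack at methyl) leaves aryl bromides untouched, and the cyclic bromoborate should hydrolyse to the catechol on work-up.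

Step 3
Reactants: 5 3,6-dibromobenzene-1,2-diol; 6 pivaloyl chloride
Product: 7 3,6-dibromo-2-hydroxyphenyl pivalate
Conditions: 6 (1.0 equiv), Et3N (1.1 equiv), CH2Cl2, −20 → 0 °C, under argon
Reagents that add atoms: pivaloyl chloride 6, CC(C)(C)C(=O)Cl
Why: Base-mediated O-acylation (nucleophilic acyl substitution) of the symmetric catechol should stop after one ester, because the remaining hydroxyl lies between a bromine and the tert-butyl ester and is both hindered and less nucleophilic.

Step 4
Reactants: 7 3,6-dibromo-2-hydroxyphenyl pivalate; 8 2,4-dibromophenol
Product: 10 3,6-dibromo-2-(3,5-dibromo-2-hydroxyphenoxy)phenyl pivalate, via 6-aryloxy-2,4-dibromocyclohexa-2,4-dienone 9 (not isolated)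
Conditions: boron-doped diamond (BDD) anode, Pt cathode, undivided cell; 7 (3 equiv), Bu3MeN+ MeOSO3− (0.1 M), HFIP, rt; 8 fed slowly; constant current held at the foot of the oxidation wave of 8, about 2 F per mol of 8; excess 7 recovered
Reagents that add atoms: none
Why: Proposed new method: 8 is the easier phenol to oxidise (its bromines ortho and para to the hydroxyl donate by resonance, whereas 7 carries an acyloxy group and a meta bromine), so the anode should convert only 8 into the HFIP-solvated phenoxyl radical and, after a second electron, the phenoxonium ion; the hydroxyl oxygen of 7 adds at C6, the only ortho carbon of ring A bearing hydrogen, and dienone 9 tautomerises to phenol 10 while the two protons leave as H2 at the cathode. The closest known reaction types are the anodic dehydrogenative cross-coupling of phenols at BDD in HFIP, which normally forms C–C bonds, and the anodic or enzymatic O–C dimerisation of ortho-halophenols to ortho-aryloxyphenols. No ring closes and no stereocentre remains, since the sp3 carbon of 9 is lost on enolisation. The step needs cross- over homo-coupling, which the gap in oxidation potential, the excess of 7 and the slow feed of 8 are meant to secure, and O–C over C–C bond formation, which is favoured because the ring carbons of 7 are deactivated by two bromines and the ester while adducts at the bromine-bearing C2 and C4 of ring A cannot aromatise. The pivalate also prevents oxidation of ring B to an ortho-quinone and closure of 10 to a dibenzodioxin, and HFIP solvation with a limited charge should guard 10 against further oxidation.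

Step 5
Reactants: 10 3,6-dibromo-2-(3,5-dibromo-2-hydroxyphenoxy)phenyl pivalate
Product: 11 3,6-dibromo-2-(3,5-dibromo-2-hydroxyphenoxy)phenol
Conditions: K2CO3 (3 equiv), MeOH, rt; then 1 M HCl
Reagents that add atoms: none
Why: Base-mediated transesterification (methanolysis) should cleave the aryl ester because the bromophenoxide is a good leaving group, while the diaryl ether and the four aryl bromides are inert to carbonate in methanol at room temperature.

**Compound list**

1 | veratrole (1,2-dimethoxybenzene) | COc1ccccc1OC | starting material
2 | 3,6-dilithio-1,2-dimethoxybenzene | COc1c([Li])ccc([Li])c1OC | intermediate (not isolated)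
3 | 1,4-dibromo-2,3-dimethoxybenzene | COc1c(Br)ccc(Br)c1OC | intermediate
4 | 2,4,7-tribromo-1,3,2-benzodioxaborole | BrB1Oc2c(Br)ccc(Br)c2O1 | intermediate (not isolated)
5 | 3,6-dibromobenzene-1,2-diol | Oc1c(Br)ccc(Br)c1O | intermediate
6 | pivaloyl chloride | CC(C)(C)C(=O)Cl | starting material
7 | 3,6-dibromo-2-hydroxyphenyl pivalate | CC(C)(C)C(=O)Oc1c(Br)ccc(Br)c1O | intermediate
8 | 2,4-dibromophenol | Oc1ccc(Br)cc1Br | starting material
9 | 3,6-dibromo-2-[(3,5-dibromo-6-oxocyclohexa-2,4-dien-1-yl)oxy]phenyl pivalate (racemic, transient) | CC(C)(C)C(=O)Oc1c(Br)ccc(Br)c1OC1C=C(Br)C=C(Br)C1=O | intermediate (not isolated)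
10 | 3,6-dibromo-2-(3,5-dibromo-2-hydroxyphenoxy)phenyl pivalate | CC(C)(C)C(=O)Oc1c(Br)ccc(Br)c1Oc1cc(Br)cc(Br)c1O | intermediate
11 | 3,6-dibromo-2-(3,5-dibromo-2-hydroxyphenoxy)phenol | Oc1c(Br)cc(Br)cc1Oc1c(Br)ccc(Br)c1O | target

**Count**

Total steps: 5. Longest linear sequence: 5 steps (1 → 11); 6 and 8 enter as bought materials.

**Steps most likely to fail**

Step 4. The oxidised form of ring A may be captured through carbon instead of oxygen (the para carbon of 7) or by a second molecule of 8, and 10 may be oxidised further with loss of bromine. The fallback makes the ether by nucleophilic aromatic substitution and sets out from 7. Reaction of 7 with 2,4-dibromo-6-fluorobenzaldehyde (O=Cc1c(F)cc(Br)cc1Br; K2CO3, DMF, 60 °C) should displace the fluoride ortho to the formyl group and give 3,6-dibromo-2-(3,5-dibromo-2-formylphenoxy)phenyl pivalate F1. Baeyer–Villiger oxidation with mCPBA (CH2Cl2, rt) should then turn the aldehyde into the aryl formate 3,6-dibromo-2-[3,5-dibromo-2-(formyloxy)phenoxy]phenyl pivalate F2. Brief methanolysis of the formate (KHCO3, MeOH, 0 °C) comes back to the route at 10.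

Step 1. The second metalation may stall, and bromine may be scrambled by lithium–bromine exchange between aryllithium and aryl bromide during the quench. The fallback uses silicon as a placeholder and sets out from 1. Lithiation (n-BuLi, TMEDA) and quench with Me3SiCl, repeated once on the crude mixture, should give 1,2-dimethoxy-3,6-bis(trimethylsilyl)benzene F3; C–Si bonds are inert to n-BuLi, so the second metalation can be driven to completion. Ipso-bromodesilylation with Br2 in CH2Cl2 at 0 °C comes back to the route at 3.

Step 3. Acylation may run on to the diester while diol remains, leaving a mixture of three components. The fallback over-acylates and then removes one group, setting out from 5. Exhaustive acylation (excess 6, Et3N, catalytic DMAP, CH2Cl2) should give 3,6-dibromo-1,2-phenylene bis(2,2-dimethylpropanoate) F4. One equivalent of pyrrolidine (THF, 0 °C → rt) should then remove a single acyl group by aminolysis, because the phenoxide formed deactivates the neighbouring ester. Acidic work-up comes back to the route at 7.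

**Further compounds**

F1 | step 4 | 3,6-dibromo-2-(3,5-dibromo-2-formylphenoxy)phenyl pivalate | CC(C)(C)C(=O)Oc1c(Br)ccc(Br)c1Oc1cc(Br)cc(Br)c1C=O
F2 | step 4 | 3,6-dibromo-2-[3,5-dibromo-2-(formyloxy)phenoxy]phenyl pivalate | CC(C)(C)C(=O)Oc1c(Br)ccc(Br)c1Oc1cc(Br)cc(Br)c1OC=O
F3 | step 1 | 1,2-dimethoxy-3,6-bis(trimethylsilyl)benzene | COc1c([Si](C)(C)C)ccc([Si](C)(C)C)c1OC
F4 | step 3 | 3,6-dibromo-1,2-phenylene bis(2,2-dimethylpropanoate) | CC(C)(C)C(=O)Oc1c(Br)ccc(Br)c1OC(=O)C(C)(C)C
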